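**Plan**
1. Retrosynthesis: the C6–C6' biaryl bond is cut first (Suzuki–Miyaura) into two flavan-3,4-diol halves that differ only at C4. The 4R (3,4-cis) half is traced back to the 4S (3,4-trans) half by oxidation and hydride return at C4, so one monomer serves both halves.
2. In that monomer the O1–C8a bond of ring C is cut. C8a is the ring A carbon ortho to the C4 side chain and the C2 oxygen is five bonds away, so a bromide on C8a and the free C2 hydroxyl can close ring C without touching any stereocentre. The open chain is then cut at C2–aryl (Grignard on a Weinreb amide) and at C3–C4 (glycolate aldol).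
3. Forward order: ring A aldehyde with Br at the future C8a → aldol (C3–C4) → aryl ketone → 1,3-syn diol → ring C by aryl–O closure → bromination at C6 → C4 inversion on one portion, borylation of the other → biaryl → hydrogenolysis.
4. Stereochemistry: C3 and C4 come from an Evans syn aldol with (R)-4-benzyloxazolidin-2-one, and C2 from a chelate-controlled 1,3-syn reduction. The 2,3-cis and 3,4-trans ring relationships follow by retention in the ring closure. The 4R centre of the other half comes from hydride attack anti to the axial 3-benzyloxy group. The biaryl axis has only two ortho substituents and is not a stereo-element.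

Key step: step 8

Remark: atoms are numbered as in the flavan skeleton (O1, C2–C4, C4a, C5–C8, C8a), also in open-chain precursors; primed numbers belong to the 4S half. [4-(Benzyloxy)phenyl]magnesium bromide is taken as the commercial THF solution.

**Step 1**
Reactants: 1 2-bromo-3-hydroxy-4-methoxybenzaldehyde
Product: 2 2-bromo-3,4-dihydroxybenzaldehyde
Conditions: BBr3 (2.5 equiv), CH2Cl2, −78 °C to rt; H2O
Reagents that add atoms: none
Why: Boron tribromide O-demethylation of the aryl methyl ether should free the second phenol, so that both ring A oxygens can carry benzyl groups that leave in the last step.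

**Step 2**
Reactants: 2 2-bromo-3,4-dihydroxybenzaldehyde
Product: 3 3,4-bis(benzyloxy)-2-bromobenzaldehyde
Conditions: BnBr (2.3 equiv), K2CO3, DMF, 60 °C
Reagents that add atoms: benzyl bromide, BrCc1ccccc1
Why: Williamson etherification of both phenoxides; aldehyde and aryl bromide are inert to carbonate.

**Step 3**
Reactants: 4 (R)-4-benzyloxazolidin-2-one; 5 2-(benzyloxy)acetyl chloride
Product: 7 (R)-4-benzyl-3-[2-(benzyloxy)acetyl]oxazolidin-2-one, via lithium oxazolidinide 6 (not isolated)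
Conditions: n-BuLi, THF, −78 °C; then 5, −78 to 0 °C
Reagents that add atoms: none
Why: N-acylation of the lithiated oxazolidinone by the acid chloride (loading of the Evans auxiliary); the auxiliary stereocentre is not touched.

**Step 4**
Reactants: 7 (R)-4-benzyl-3-[2-(benzyloxy)acetyl]oxazolidin-2-one; 3 3,4-bis(benzyloxy)-2-bromobenzaldehyde
Product: 9 (R)-4-benzyl-3-[(2R,3S)-2-(benzyloxy)-3-[3,4-bis(benzyloxy)-2-bromophenyl]-3-hydroxypropanoyl]oxazolidin-2-one, via dibutylboron Z-enolate 8 (not isolated)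
Conditions: Bu2BOTf (1.2 equiv), Et3N (1.4 equiv), CH2Cl2, −78 to 0 °C; then 3, −78 to 0 °C; pH 7 buffer, MeOH, 30% H2O2, 0 °C
Reagents that add atoms: none
Why: Evans syn glycolate aldol, in which the Z-boron enolate adds to the aldehyde through a Zimmerman–Traxler chair on the enolate face away from the auxiliary benzyl group, should set the future C3 (R) and C4 (S) in a syn relationship.

**Step 5**
Reactants: 9 (R)-4-benzyl-3-[(2R,3S)-2-(benzyloxy)-3-[3,4-bis(benzyloxy)-2-bromophenyl]-3-hydroxypropanoyl]oxazolidin-2-one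
Product: 10 (2R,3S)-2-(benzyloxy)-3-[3,4-bis(benzyloxy)-2-bromophenyl]-3-hydroxy-N-methoxy-N-methylpropanamide
Conditions: MeNH(OMe)·HCl (3 equiv), AlMe3 (3 equiv), CH2Cl2, −10 °C to rt; aq. Rochelle salt
Reagents that add atoms: N,O-dimethylhydroxylamine hydrochloride, CNOC.Cl
Why: Aluminium amide transamination of the imide (Weinreb amide formation), helped by the free β-hydroxyl, should release the auxiliary without touching the two stereocentres.

**Step 6**
Reactants: 10 (2R,3S)-2-(benzyloxy)-3-[3,4-bis(benzyloxy)-2-bromophenyl]-3-hydroxy-N-methoxy-N-methylpropanamide; 11 [4-(benzyloxy)phenyl]magnesium bromide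
Product: 12 (2R,3S)-2-(benzyloxy)-3-[3,4-bis(benzyloxy)-2-bromophenyl]-1-[4-(benzyloxy)phenyl]-3-hydroxypropan-1-one
Conditions: 11 (3 equiv), THF, 0 °C; sat. aq. NH4Cl
Reagents that add atoms: none
Why: Grignard addition to the Weinreb amide stops at the chelated tetrahedral adduct and gives the aryl ketone on work-up; one equivalent of 11 is spent on the hydroxyl and the aryl bromide does not exchange at 0 °C.

**Step 7**
Reactants: 12 (2R,3S)-2-(benzyloxy)-3-[3,4-bis(benzyloxy)-2-bromophenyl]-1-[4-(benzyloxy)phenyl]-3-hydroxypropan-1-one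
Product: 14 (1S,2S,3R)-2-(benzyloxy)-1-[3,4-bis(benzyloxy)-2-bromophenyl]-3-[4-(benzyloxy)phenyl]propane-1,3-diol, via diethylboron chelate 13 (not isolated)
Conditions: Et2BOMe (1.2 equiv), THF/MeOH 4:1, −78 °C; NaBH4, −78 °C; pH 7 buffer, 30% H2O2, 0 °C
Reagents that add atoms: none
Why: Narasaka–Prasad reduction, in which the boron chelate holds hydroxyl and ketone in a six-membered half-chair and external hydride attacks axially, should set the new carbinol (future C2, R) 1,3-syn to C4 and give the all-syn chain.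

**Step 8**
Reactants: 14 (1S,2S,3R)-2-(benzyloxy)-1-[3,4-bis(benzyloxy)-2-bromophenyl]-3-[4-(benzyloxy)phenyl]propane-1,3-diol
Product: 15 (2R,3R,4S)-3,7,8-tris(benzyloxy)-2-[4-(benzyloxy)phenyl]chroman-4-ol
Conditions: CuI (10 mol %), 3,4,7,8-tetramethyl-1,10-phenanthroline (20 mol %), Cs2CO3 (2 equiv), toluene (0.05 M), 110 °C, argon
Reagents that add atoms: none
Why: The caesium alkoxide of the C2 hydroxyl binds phenanthroline-ligated monovalent copper, the C8a–Br bond adds oxidatively to give an aryl(alkoxo) trivalent copper species in a seven-membered chelate, and reductive elimination forms O1–C8a. The closest known reaction type is the intramolecular Ullmann-type O-arylation of secondary alcohols with aryl bromides (copper-catalysed chroman synthesis). Ring C closes in a 6-exo mode at the sp2 carbon C8a, the bromide leaving outside the new ring. No stereocentre is made or broken: the C2–O bond stays intact, so the syn C2/C3 pair of 14 becomes the 2,3-cis flavan and the syn C3/C4 pair the 3,4-trans carbinol by retention, an outcome that closures through the C2–O bond of such benzylic alcohols tend to miss. The step needs oxygen selectivity and site selectivity on ring A; the first is secured because the C3 oxygen is benzylated and the C4 oxygen could only close a four-membered ring, the second because bromine marks C8a alone, so the equally placed ortho carbon C5 cannot compete. Because 15 is the source of both halves, this one closure makes ring C of each.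

**Step 9**
Reactants: 15 (2R,3R,4S)-3,7,8-tris(benzyloxy)-2-[4-(benzyloxy)phenyl]chroman-4-ol
Product: 16 (2R,3R,4S)-3,7,8-tris(benzyloxy)-2-[4-(benzyloxy)phenyl]-6-bromochroman-4-ol
Conditions: NBS (1.05 equiv), MeCN, 0 °C, dark
Reagents that add atoms: N-bromosuccinimide, O=C1CCC(=O)N1Br
Why: Electrophilic aromatic bromination should go to C6, which is para to O1 and ortho to the 7-benzyloxy group, whereas C5 is activated only by the twisted 8-benzyloxy group and the other rings are far less electron-rich.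

**Step 10**
Reactants: 16 (2R,3R,4S)-3,7,8-tris(benzyloxy)-2-[4-(benzyloxy)phenyl]-6-bromochroman-4-ol
Product: 17 (2R,3S)-3,7,8-tris(benzyloxy)-2-[4-(benzyloxy)phenyl]-6-bromochroman-4-one
Conditions: Dess–Martin periodinane (1.3 equiv), NaHCO3, CH2Cl2, 0 °C to rt; used crude
Reagents that add atoms: none
Why: Dess–Martin oxidation of the only free hydroxyl under buffered, non-basic conditions should give the 2,3-cis ketone without enolising C3 (the descriptor at C3 changes by priority only).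

**Step 11**
Reactants: 17 (2R,3S)-3,7,8-tris(benzyloxy)-2-[4-(benzyloxy)phenyl]-6-bromochroman-4-one
Product: 18 (2R,3R,4R)-3,7,8-tris(benzyloxy)-2-[4-(benzyloxy)phenyl]-6-bromochroman-4-ol
Conditions: NaBH4, CeCl3·7H2O, MeOH/THF, −40 °C
Reagents that add atoms: none
Why: Luche-type borohydride reduction, in which hydride attacks C4 axially from the face anti to the axial 3-benzyloxy group (2-aryl equatorial), should place the new hydroxyl cis to O3 and make C4 R.

**Step 12**
Reactants: 16 (2R,3R,4S)-3,7,8-tris(benzyloxy)-2-[4-(benzyloxy)phenyl]-6-bromochroman-4-ol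
Product: 19 (2R,3R,4S)-3,7,8-tris(benzyloxy)-2-[4-(benzyloxy)phenyl]-6-(4,4,5,5-tetramethyl-1,3,2-dioxaborolan-2-yl)chroman-4-ol
Conditions: B2pin2 (1.3 equiv), Pd(dppf)Cl2 (5 mol %), KOAc, 1,4-dioxane, 90 °C
Reagents that add atoms: bis(pinacolato)diboron, CC1(C)OB(OC1(C)C)B1OC(C)(C)C(C)(C)O1
Why: Miyaura borylation of the aryl bromide; acetate as the base leaves the free benzylic carbinol alone.

**Step 13**
Reactants: 18 (2R,3R,4R)-3,7,8-tris(benzyloxy)-2-[4-(benzyloxy)phenyl]-6-bromochroman-4-ol; 19 (2R,3R,4S)-3,7,8-tris(benzyloxy)-2-[4-(benzyloxy)phenyl]-6-(4,4,5,5-tetramethyl-1,3,2-dioxaborolan-2-yl)chroman-4-ol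
Product: 20 (2R,2'R,3R,3'R,4R,4'S)-3,3',7,7',8,8'-hexakis(benzyloxy)-2,2'-bis[4-(benzyloxy)phenyl]-[6,6'-bichromane]-4,4'-diol
Conditions: Pd(OAc)2 (5 mol %), SPhos (10 mol %), K3PO4, toluene/H2O 10:1, 80 °C
Reagents that add atoms: none
Why: Suzuki–Miyaura cross-coupling should join C6 to C6'; SPhos copes with the two ortho benzyloxy groups, and no stereocentre is involved.

**Step 14**
Reactants: 20 (2R,2'R,3R,3'R,4R,4'S)-3,3',7,7',8,8'-hexakis(benzyloxy)-2,2'-bis[4-(benzyloxy)phenyl]-[6,6'-bichromane]-4,4'-diol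
Product: 21 (2R,2'R,3R,3'R,4R,4'S)-2,2'-bis(4-hydroxyphenyl)-[6,6'-bichromane]-3,3',4,4',7,7',8,8'-octol
Conditions: H2 (1 atm), Pd(OH)2/C, THF/MeOH 1:1, rt, stopped at full debenzylation; filtration under argon
Reagents that add atoms: none
Why: Hydrogenolysis of the six aryl and two alkyl benzyl ethers under neutral conditions; with no acid present the C4 carbinols should be neither epimerised nor reduced.

**Compound list**
1 | 2-bromo-3-hydroxy-4-methoxybenzaldehyde | O=Cc1ccc(OC)c(O)c1Br | starting material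
2 | 2-bromo-3,4-dihydroxybenzaldehyde | O=Cc1ccc(O)c(O)c1Br | intermediate
3 | 3,4-bis(benzyloxy)-2-bromobenzaldehyde | O=Cc1ccc(OCc2ccccc2)c(OCc2ccccc2)c1Br | intermediate
4 | (R)-4-benzyloxazolidin-2-one | O=C1N[C@H](Cc2ccccc2)CO1 | starting material
5 | 2-(benzyloxy)acetyl chloride | O=C(Cl)COCc1ccccc1 | starting material
6 | lithium (R)-4-benzyl-2-oxooxazolidin-3-ide | [Li]N1C(=O)OC[C@H]1Cc1ccccc1 | intermediate
7 | (R)-4-benzyl-3-[2-(benzyloxy)acetyl]oxazolidin-2-one | O=C(COCc1ccccc1)N1C(=O)OC[C@H]1Cc1ccccc1 | intermediate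
8 | (R,Z)-4-benzyl-3-{2-(benzyloxy)-1-[(dibutylboranyl)oxy]ethenyl}oxazolidin-2-one | CCCCB(CCCC)O/C(=C\OCc1ccccc1)N1C(=O)OC[C@H]1Cc1ccccc1 | intermediate
9 | (R)-4-benzyl-3-[(2R,3S)-2-(benzyloxy)-3-[3,4-bis(benzyloxy)-2-bromophenyl]-3-hydroxypropanoyl]oxazolidin-2-one | O=C([C@H](OCc1ccccc1)[C@@H](O)c1ccc(OCc2ccccc2)c(OCc2ccccc2)c1Br)N1C(=O)OC[C@H]1Cc1ccccc1 | intermediate
10 | (2R,3S)-2-(benzyloxy)-3-[3,4-bis(benzyloxy)-2-bromophenyl]-3-hydroxy-N-methoxy-N-methylpropanamide | CON(C)C(=O)[C@H](OCc1ccccc1)[C@@H](O)c1ccc(OCc2ccccc2)c(OCc2ccccc2)c1Br | intermediate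
11 | [4-(benzyloxy)phenyl]magnesium bromide | Br[Mg]c1ccc(OCc2ccccc2)cc1 | starting material
12 | (2R,3S)-2-(benzyloxy)-3-[3,4-bis(benzyloxy)-2-bromophenyl]-1-[4-(benzyloxy)phenyl]-3-hydroxypropan-1-one | O=C(c1ccc(OCc2ccccc2)cc1)[C@H](OCc1ccccc1)[C@@H](O)c1ccc(OCc2ccccc2)c(OCc2ccccc2)c1Br | intermediate
13 | (2R,3S)-2-(benzyloxy)-3-[3,4-bis(benzyloxy)-2-bromophenyl]-1-[4-(benzyloxy)phenyl]-3-[(diethylboranyl)oxy]propan-1-one | O=C(c1ccc(OCc2ccccc2)cc1)[C@H](OCc1ccccc1)[C@@H](OB(CC)CC)c1ccc(OCc2ccccc2)c(OCc2ccccc2)c1Br | intermediate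
14 | (1S,2S,3R)-2-(benzyloxy)-1-[3,4-bis(benzyloxy)-2-bromophenyl]-3-[4-(benzyloxy)phenyl]propane-1,3-diol | O[C@H](c1ccc(OCc2ccccc2)cc1)[C@H](OCc1ccccc1)[C@@H](O)c1ccc(OCc2ccccc2)c(OCc2ccccc2)c1Br | intermediate
15 | (2R,3R,4S)-3,7,8-tris(benzyloxy)-2-[4-(benzyloxy)phenyl]chroman-4-ol | c1cc2c(c(OCc3ccccc3)c1OCc1ccccc1)O[C@H](c1ccc(OCc3ccccc3)cc1)[C@H](OCc1ccccc1)[C@H]2O | intermediate
16 | (2R,3R,4S)-3,7,8-tris(benzyloxy)-2-[4-(benzyloxy)phenyl]-6-bromochroman-4-ol | Brc1cc2c(c(OCc3ccccc3)c1OCc1ccccc1)O[C@H](c1ccc(OCc3ccccc3)cc1)[C@H](OCc1ccccc1)[C@H]2O | intermediate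
17 | (2R,3S)-3,7,8-tris(benzyloxy)-2-[4-(benzyloxy)phenyl]-6-bromochroman-4-one | Brc1cc2c(c(OCc3ccccc3)c1OCc1ccccc1)O[C@H](c1ccc(OCc3ccccc3)cc1)[C@H](OCc1ccccc1)C2=O | intermediate
18 | (2R,3R,4R)-3,7,8-tris(benzyloxy)-2-[4-(benzyloxy)phenyl]-6-bromochroman-4-ol | Brc1cc2c(c(OCc3ccccc3)c1OCc1ccccc1)O[C@H](c1ccc(OCc3ccccc3)cc1)[C@H](OCc1ccccc1)[C@@H]2O | intermediate
19 | (2R,3R,4S)-3,7,8-tris(benzyloxy)-2-[4-(benzyloxy)phenyl]-6-(4,4,5,5-tetramethyl-1,3,2-dioxaborolan-2-yl)chroman-4-ol | CC1(C)OB(OC1(C)C)c1cc2c(c(OCc3ccccc3)c1OCc1ccccc1)O[C@H](c1ccc(OCc3ccccc3)cc1)[C@H](OCc1ccccc1)[C@H]2O | intermediate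
20 | (2R,2'R,3R,3'R,4R,4'S)-3,3',7,7',8,8'-hexakis(benzyloxy)-2,2'-bis[4-(benzyloxy)phenyl]-[6,6'-bichromane]-4,4'-diol | c1(-c3cc4c(c(OCc5ccccc5)c3OCc3ccccc3)O[C@H](c3ccc(OCc5ccccc5)cc3)[C@H](OCc3ccccc3)[C@H]4O)cc2c(c(OCc3ccccc3)c1OCc1ccccc1)O[C@H](c1ccc(OCc3ccccc3)cc1)[C@H](OCc1ccccc1)[C@@H]2O | intermediate
21 | (2R,2'R,3R,3'R,4R,4'S)-2,2'-bis(4-hydroxyphenyl)-[6,6'-bichromane]-3,3',4,4',7,7',8,8'-octol | Oc1ccc([C@H]2Oc3c(cc(-c4cc5c(c(O)c4O)O[C@H](c4ccc(O)cc4)[C@H](O)[C@H]5O)c(O)c3O)[C@@H](O)[C@H]2O)cc1 | target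

**Step count and risks**
Total steps: 14. Longest linear sequence: 12 steps (steps 1, 2, 4, 5, 6, 7, 8, 9, 10, 11, 13, 14).

The three steps most likely to fail:

- **Step 8.** The hindered, electron-rich C8a–Br bond may resist oxidative addition, or the copper alkoxide of the benzylic C4 hydroxyl may divert the catalyst into hydrodebromination with oxidation at C4. The fallback closes ring C from the other side, through the O1–C2 bond with inversion; it sets out from 12 and comes back at 15. Ketone 12 is reduced 1,3-anti with Me4NBH(OAc)3 (MeCN/AcOH, −20 °C, Evans–Saksena) to the C2 epimer of 14, (1S,2S,3S)-2-(benzyloxy)-1-[3,4-bis(benzyloxy)-2-bromophenyl]-3-[4-(benzyloxy)phenyl]propane-1,3-diol F1. Borylation (B2pin2, Pd(OAc)2, XPhos, KOAc, dioxane, 90 °C) gives the corresponding aryl pinacol boronate F2, and NaBO3·4H2O in THF/H2O oxidises it to the 2-hydroxyphenyl diol F3. Mitsunobu closure (PPh3, DIAD, THF, 0 °C), in which the phenol displaces the activated C2 hydroxyl in a 6-exo-tet substitution with inversion, should return to 15.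

- **Step 10.** The C3 configuration may be lost by enolisation of the cis-3-benzyloxy ketone, or ring C may open by β-elimination of the O1 phenoxide, before the hydride of step 11 arrives. The fallback inverts C4 without a carbonyl intermediate; it sets out from 16 and comes back at 18. Mitsunobu reaction of 16 with 4-nitrobenzoic acid (PPh3, DIAD, toluene, −20 °C) should give the C4-inverted ester (2R,3S,4R)-3,7,8-tris(benzyloxy)-2-[4-(benzyloxy)phenyl]-6-bromochroman-4-yl 4-nitrobenzoate F4 (the 3S descriptor is a priority change only). Methanolysis (K2CO3, MeOH, 0 °C) returns to 18.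

- **Step 14.** Once the phenols are free, the benzylic C4–O bonds (the 7-oxygen is para to C4a) may be hydrogenolysed, or ring C may open at C2 on long exposure. The fallback masks the carbinols before hydrogenolysis; it sets out from 20 and comes back at 21. Silylation of both C4 hydroxyls (TBSOTf, 2,6-lutidine, CH2Cl2, −78 °C) gives the 4,4'-bis-O-(tert-butyldimethylsilyl) ether of 20 F5. Hydrogenolysis as in step 14 gives the 4,4'-bis-O-(tert-butyldimethylsilyl) ether of 21 F6, in which the bulky silyl groups shield the benzylic C–O bonds. Buffered fluoride (TBAF/AcOH 1:1, THF, 0 °C, argon) returns to 21.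

**Further compounds**
F1 | step 8 | (1S,2S,3S)-2-(benzyloxy)-1-[3,4-bis(benzyloxy)-2-bromophenyl]-3-[4-(benzyloxy)phenyl]propane-1,3-diol | O[C@@H](c1ccc(OCc2ccccc2)cc1)[C@H](OCc1ccccc1)[C@@H](O)c1ccc(OCc2ccccc2)c(OCc2ccccc2)c1Br
F2 | step 8 | (1S,2S,3S)-2-(benzyloxy)-1-[3,4-bis(benzyloxy)-2-(4,4,5,5-tetramethyl-1,3,2-dioxaborolan-2-yl)phenyl]-3-[4-(benzyloxy)phenyl]propane-1,3-diol | O[C@@H](c1ccc(OCc2ccccc2)cc1)[C@H](OCc1ccccc1)[C@@H](O)c1ccc(OCc2ccccc2)c(OCc2ccccc2)c1B1OC(C)(C)C(C)(C)O1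
F3 | step 8 | (1S,2S,3S)-2-(benzyloxy)-1-[3,4-bis(benzyloxy)-2-hydroxyphenyl]-3-[4-(benzyloxy)phenyl]propane-1,3-diol | O[C@@H](c1ccc(OCc2ccccc2)cc1)[C@H](OCc1ccccc1)[C@@H](O)c1ccc(OCc2ccccc2)c(OCc2ccccc2)c1O
F4 | step 10 | (2R,3S,4R)-3,7,8-tris(benzyloxy)-2-[4-(benzyloxy)phenyl]-6-bromochroman-4-yl 4-nitrobenzoate | Brc1cc2c(c(OCc3ccccc3)c1OCc1ccccc1)O[C@H](c1ccc(OCc3ccccc3)cc1)[C@H](OCc1ccccc1)[C@@H]2OC(=O)c1ccc([N+](=O)[O-])cc1
F5 | step 14 | 4,4'-bis-O-(tert-butyldimethylsilyl) ether of 20 | c1(-c3cc4c(c(OCc5ccccc5)c3OCc3ccccc3)O[C@H](c3ccc(OCc5ccccc5)cc3)[C@H](OCc3ccccc3)[C@H]4O[Si](C)(C)C(C)(C)C)cc2c(c(OCc3ccccc3)c1OCc1ccccc1)O[C@H](c1ccc(OCc3ccccc3)cc1)[C@H](OCc1ccccc1)[C@@H]2O[Si](C)(C)C(C)(C)C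
F6 | step 14 | 4,4'-bis-O-(tert-butyldimethylsilyl) ether of 21 | c1(-c3cc4c(c(O)c3O)O[C@H](c3ccc(O)cc3)[C@H](O)[C@H]4O[Si](C)(C)C(C)(C)C)cc2c(c(O)c1O)O[C@H](c1ccc(O)cc1)[C@H](O)[C@@H]2O[Si](C)(C)C(C)(C)C
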